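**Plan**

- Retrosynthetic cuts: the furan ring at O1–C2 and C2–C3 (the ring B–CH unit leaves as a benzylic sulfonium ylide); the C3 formyl group goes back to a nitromethyl group; the C5 prenyl group goes back to an allyl group on O4 (C5–C1' by Claisen rearrangement, the trisubstituted alkene by cross-metathesis).
- Enabling feature: C2 lies between O1 and C3 and carries nothing but ring B, and C3 carries a single carbon, so C2 can be inserted as one carbon between a phenoxide oxygen and the β-carbon of an ortho-(2-nitrovinyl)phenol.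
- Forward order: ring A comes from a phloroglucinaldehyde ether (steps 1–3) and ring B from 4-methylresorcinol (steps 4–6); the dihydrofuran ring closes in step 7 and is aromatised in step 9 after the Nef reaction (step 8).
- The allyl group then moves from O4 to C5, which frees the C4 hydroxyl (step 10), is extended to prenyl (step 11), and the pivalates are removed (step 12); the prenyl unit therefore never meets the oxidant.
- Stereochemistry: the target has no stereocentre; C2 and C3 are formed trans and racemic in step 7 and erased in step 9; the E-nitroalkene of step 3 is the thermodynamic isomer.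

Key step: step 7

Remark: benzofuran numbering (O1, C2, C3, C3a, C4 to C7, C7a) is used throughout, ring A is the benzo ring and ring B the C2 aryl ring; compounds 13, 14 and 15 are racemic and drawn as one trans enantiomer.

**Route**

Step 1
Reactants: 1 2-hydroxy-4,6-dimethoxybenzaldehyde
Product: 2 2,6-dihydroxy-4-methoxybenzaldehyde
Conditions: BCl3 (3 equiv), CH2Cl2, −78 °C to rt; aq. HCl
Reagents that add atoms: none
Why: Chelation-directed cleavage of an aryl methyl ether: boron held at the formyl oxygen reaches only the ortho methoxy group through a six-membered chelate, so the para methoxy group (the future C6–OMe) should stay intact.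

Step 2
Reactants: 2 2,6-dihydroxy-4-methoxybenzaldehyde; 3 allyl bromide
Product: 4 2-(allyloxy)-6-hydroxy-4-methoxybenzaldehyde
Conditions: K2CO3 (1.1 equiv), acetone, 50 °C
Reagents that add atoms: none
Why: Williamson ether synthesis on a mirror-symmetric diol: both hydroxyls are equivalent, and after the first alkylation the remaining one is held in a hydrogen bond to the formyl oxygen and reacts much more slowly, which should stop the reaction at the monoether.

Step 3
Reactants: 4 2-(allyloxy)-6-hydroxy-4-methoxybenzaldehyde; 5 nitromethane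
Product: 6 (E)-3-(allyloxy)-5-methoxy-2-(2-nitrovinyl)phenol
Conditions: NH4OAc, MeNO2 (solvent), 95 °C
Reagents that add atoms: none
Why: Henry (nitroaldol) condensation driven on to the conjugated nitroalkene under NH4OAc, the E isomer being the thermodynamic product; the allyl aryl ether is inert at this temperature.

Step 4
Reactants: 7 4-methylresorcinol
Product: 8 2,4-bis(pivaloyloxy)toluene
Conditions: PivCl (2.3 equiv), Et3N, DMAP (cat.), CH2Cl2, 0 °C to rt
Reagents that add atoms: pivaloyl chloride, CC(C)(C)C(=O)Cl
Why: DMAP-catalysed O-acylation of both phenols; the pivalates make ring B electron-poor for the next steps and are hindered at the carbonyl carbon.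

Step 5
Reactants: 8 2,4-bis(pivaloyloxy)toluene
Product: 9 2,4-bis(pivaloyloxy)benzyl bromide
Conditions: NBS (1.05 equiv), AIBN (cat.), PhCF3, 85 °C
Reagents that add atoms: N-bromosuccinimide, O=C1CCC(=O)N1Br
Why: Wohl–Ziegler radical bromination at the only benzylic position; the acyloxy groups deactivate the ring toward electrophilic bromination, and starting from the toluene avoids a 2-acyloxybenzyl alkoxide that could take up the neighbouring acyl group.

Step 6
Reactants: 9 2,4-bis(pivaloyloxy)benzyl bromide
Product: 10 1-[2,4-bis(pivaloyloxy)benzyl]tetrahydrothiophenium bromide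
Conditions: tetrahydrothiophene (1.5 equiv), acetone, rt
Reagents that add atoms: tetrahydrothiophene, C1CCSC1
Why: SN2 alkylation of the sulfide by the benzylic bromide gives the sulfonium salt, which is expected to precipitate from acetone.

Step 7
Reactants: 6 (E)-3-(allyloxy)-5-methoxy-2-(2-nitrovinyl)phenol; 10 1-[2,4-bis(pivaloyloxy)benzyl]tetrahydrothiophenium bromide
Product: 13 trans-4-(allyloxy)-2-[2,4-bis(pivaloyloxy)phenyl]-6-methoxy-3-(nitromethyl)-2,3-dihydrobenzofuran (racemic), via sulfonium ylide 11 (not isolated), via sulfonium nitronate adduct 12 (not isolated)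
Conditions: Cs2CO3 (2.5 equiv), CH2Cl2, 0 °C to rt
Reagents that add atoms: none
Why: Cs2CO3 deprotonates the phenol of 6 and the benzylic position of 10, and ylide 11 adds through carbon to the β-carbon of the nitroalkene (the benzylic carbon that becomes C3), forming C2–C3 and the sulfonium nitronate 12. The ortho phenoxide then displaces tetrahydrothiophene at the sulfonium-bearing carbon by intramolecular SN2 substitution, a 5-exo-tet closure that forms O1–C2 and the dihydrofuran ring. The closest known reaction type is the formal [4+1] annulation of sulfur ylides with ortho-hydroxyaryl Michael acceptors and ortho-quinone methides to trans-2,3-dihydrobenzofurans. C2 and C3 are set relative to each other by the substrate: closure goes with inversion at C2 through the adduct conformer that keeps the ring B aryl group and the nitromethyl group on opposite faces, the acidic C–H next to sulfur letting the adduct diastereomers equilibrate, and no absolute control is needed because both centres are erased in step 9. The step needs oxygen alkylation by the phenoxide to beat closure through the nitronate carbon (3-exo-tet, nitrocyclopropane) or the nitronate oxygen (isoxazoline N-oxide), which the more nucleophilic phenoxide, held five atoms from the electrophilic carbon, should secure. It also needs the ylide carbon to spare the neighbouring ester and the benzylic C–S bond not to ionise, which the tert-butyl bulk and the electron-withdrawing character of the two pivaloyloxy groups should secure.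

Step 8
Reactants: 13 trans-4-(allyloxy)-2-[2,4-bis(pivaloyloxy)phenyl]-6-methoxy-3-(nitromethyl)-2,3-dihydrobenzofuran
Product: 15 trans-4-(allyloxy)-2-[2,4-bis(pivaloyloxy)phenyl]-6-methoxy-2,3-dihydrobenzofuran-3-carbaldehyde (racemic), via potassium nitronate 14 (not isolated)
Conditions: KOtBu (1.05 equiv), THF, −40 °C; then TiCl3 (aq., 4.5 equiv), NH4OAc, THF–H2O, 0 °C to rt
Reagents that add atoms: water, O
Why: Nef reaction in its reductive form: nitronate 14, made with a hindered base that spares the pivalates, is reduced by trivalent titanium in acetate buffer and hydrolysed in the same flask, water supplying the carbonyl oxygen; no oxidant or strong acid touches the allyl ether, and epimerisation at C3 is of no consequence.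

Step 9
Reactants: 15 trans-4-(allyloxy)-2-[2,4-bis(pivaloyloxy)phenyl]-6-methoxy-2,3-dihydrobenzofuran-3-carbaldehyde
Product: 16 4-(allyloxy)-2-[2,4-bis(pivaloyloxy)phenyl]-6-methoxybenzofuran-3-carbaldehyde
Conditions: DDQ (1.5 equiv), 1,4-dioxane, 80 °C
Reagents that add atoms: none
Why: Quinone dehydrogenation of a 2-aryl-2,3-dihydrobenzofuran with a C3 carbonyl group: hydride loss from C2 (benzylic and next to O1) and proton loss from C3 give the aromatic furan and remove both stereocentres; carrying the future prenyl unit as an O-allyl ether keeps an oxidisable benzylic-allylic CH2 and a free ortho phenol away from DDQ.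

Step 10
Reactants: 16 4-(allyloxy)-2-[2,4-bis(pivaloyloxy)phenyl]-6-methoxybenzofuran-3-carbaldehyde
Product: 17 5-allyl-2-[2,4-bis(pivaloyloxy)phenyl]-4-hydroxy-6-methoxybenzofuran-3-carbaldehyde
Conditions: PhNEt2, 190 °C (sealed tube)
Reagents that add atoms: none
Why: Aromatic Claisen rearrangement ([3,3]-sigmatropic): of the two positions ortho to O4 only C5 is free (the other is the ring-fusion carbon C3a), so the allyl group should go to C5 alone, and rearomatisation frees the C4 hydroxyl without any selective ether cleavage.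

Step 11
Reactants: 17 5-allyl-2-[2,4-bis(pivaloyloxy)phenyl]-4-hydroxy-6-methoxybenzofuran-3-carbaldehyde; 18 2-methylbut-2-ene
Product: 19 2-[2,4-bis(pivaloyloxy)phenyl]-4-hydroxy-6-methoxy-5-(3-methylbut-2-enyl)benzofuran-3-carbaldehyde
Conditions: second-generation Grubbs catalyst RuCl2(=CHPh)(H2IMes)(PCy3) (5 mol %), 2-methylbut-2-ene (excess), CH2Cl2, 40 °C
Reagents that add atoms: none
Why: Olefin cross-metathesis of a terminal allyl arene with excess 2-methylbut-2-ene converts allyl into 3-methylbut-2-enyl with loss of propene; the ruthenium carbene tolerates the free phenol, the aldehyde and the esters.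

Step 12
Reactants: 19 2-[2,4-bis(pivaloyloxy)phenyl]-4-hydroxy-6-methoxy-5-(3-methylbut-2-enyl)benzofuran-3-carbaldehyde
Product: 20 2-(2,4-dihydroxyphenyl)-4-hydroxy-6-methoxy-5-(3-methylbut-2-enyl)benzofuran-3-carbaldehyde
Conditions: K2CO3 (3 equiv), MeOH, rt; aq. NH4Cl
Reagents that add atoms: none
Why: Base-mediated transesterification: methoxide cleaves the two aryl pivalates as methyl pivalate at room temperature, conditions under which the non-enolisable aldehyde, the prenyl group and the methyl ether should be stable.

**Compound list**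

1 | 2-hydroxy-4,6-dimethoxybenzaldehyde | COc1cc(O)c(C=O)c(OC)c1 | starting material
2 | 2,6-dihydroxy-4-methoxybenzaldehyde | COc1cc(O)c(C=O)c(O)c1 | intermediate
3 | allyl bromide (3-bromoprop-1-ene) | C=CCBr | starting material
4 | 2-(allyloxy)-6-hydroxy-4-methoxybenzaldehyde | COc1cc(O)c(C=O)c(OCC=C)c1 | intermediate
5 | nitromethane | C[N+](=O)[O-] | starting material
6 | (E)-3-(allyloxy)-5-methoxy-2-(2-nitrovinyl)phenol | COc1cc(O)c(/C=C/[N+](=O)[O-])c(OCC=C)c1 | intermediate
7 | 4-methylresorcinol (4-methylbenzene-1,3-diol) | Cc1ccc(O)cc1O | starting material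
8 | 2,4-bis(pivaloyloxy)toluene | Cc1ccc(OC(=O)C(C)(C)C)cc1OC(=O)C(C)(C)C | intermediate
9 | 2,4-bis(pivaloyloxy)benzyl bromide | BrCc1ccc(OC(=O)C(C)(C)C)cc1OC(=O)C(C)(C)C | intermediate
10 | 1-[2,4-bis(pivaloyloxy)benzyl]tetrahydrothiophenium bromide | [Br-].CC(C)(C)C(=O)Oc1ccc(C[S+]2CCCC2)c(OC(=O)C(C)(C)C)c1 | intermediate
11 | [2,4-bis(pivaloyloxy)phenyl](tetrahydrothiophenium-1-yl)methanide (sulfonium ylide, not isolated) | CC(C)(C)C(=O)Oc1ccc([CH-][S+]2CCCC2)c(OC(=O)C(C)(C)C)c1 | intermediate
12 | cesium salt of the Michael adduct: ring A phenoxide and nitronate with the tetrahydrothiophenium group on the future C2 (diastereomer mixture, not isolated) | [Cs+].[O-][N+]([O-])=CC(c1c([O-])cc(OC)cc1OCC=C)C(c1ccc(OC(=O)C(C)(C)C)cc1OC(=O)C(C)(C)C)[S+]1CCCC1 | intermediate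
13 | trans-4-(allyloxy)-2-[2,4-bis(pivaloyloxy)phenyl]-6-methoxy-3-(nitromethyl)-2,3-dihydrobenzofuran (racemic, one enantiomer drawn) | [O-][N+](=O)C[C@H]1[C@H](c2ccc(OC(=O)C(C)(C)C)cc2OC(=O)C(C)(C)C)Oc2cc(OC)cc(OCC=C)c12 | intermediate
14 | potassium nitronate of 13 (racemic, not isolated) | [K+].[O-][N+]([O-])=C[C@H]1[C@H](c2ccc(OC(=O)C(C)(C)C)cc2OC(=O)C(C)(C)C)Oc2cc(OC)cc(OCC=C)c12 | intermediate
15 | trans-4-(allyloxy)-2-[2,4-bis(pivaloyloxy)phenyl]-6-methoxy-2,3-dihydrobenzofuran-3-carbaldehyde (racemic, one enantiomer drawn) | O=C[C@H]1[C@H](c2ccc(OC(=O)C(C)(C)C)cc2OC(=O)C(C)(C)C)Oc2cc(OC)cc(OCC=C)c12 | intermediate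
16 | 4-(allyloxy)-2-[2,4-bis(pivaloyloxy)phenyl]-6-methoxybenzofuran-3-carbaldehyde | O=Cc1c(-c2ccc(OC(=O)C(C)(C)C)cc2OC(=O)C(C)(C)C)oc2cc(OC)cc(OCC=C)c12 | intermediate
17 | 5-allyl-2-[2,4-bis(pivaloyloxy)phenyl]-4-hydroxy-6-methoxybenzofuran-3-carbaldehyde | O=Cc1c(-c2ccc(OC(=O)C(C)(C)C)cc2OC(=O)C(C)(C)C)oc2cc(OC)c(CC=C)c(O)c12 | intermediate
18 | 2-methylbut-2-ene | CC=C(C)C | starting material
19 | 2-[2,4-bis(pivaloyloxy)phenyl]-4-hydroxy-6-methoxy-5-(3-methylbut-2-enyl)benzofuran-3-carbaldehyde | O=Cc1c(-c2ccc(OC(=O)C(C)(C)C)cc2OC(=O)C(C)(C)C)oc2cc(OC)c(CC=C(C)C)c(O)c12 | intermediate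
20 | 2-(2,4-dihydroxyphenyl)-4-hydroxy-6-methoxy-5-(3-methylbut-2-enyl)benzofuran-3-carbaldehyde | O=Cc1c(-c2ccc(O)cc2O)oc2cc(OC)c(CC=C(C)C)c(O)c12 | target

**Totals**

Total steps: 12. Longest linear sequence: 9 steps (steps 1–3, then 7–12; the ring B branch, steps 4–6 then 7–12, is equally long).

**Steps most likely to fail**

Step 7. The ylide carbon may take the acyl group from the ortho pivalate, or the benzylic C–S bond may heterolyse before the ylide is intercepted; the adduct may also close through the nitronate instead of the phenoxide. The fallback sets out from 6 and returns at 16. It brings C2 in one oxidation level higher, as an acyl anion equivalent, so that ring closure is a carbonyl condensation and no dehydrogenation is needed. Commercial 2,4-dihydroxybenzaldehyde is pivaloylated (PivCl, Et3N, DMAP, CH2Cl2) to 2,4-bis(pivaloyloxy)benzaldehyde F1. A Stetter addition of F1 to 6 under thiazolium carbene catalysis (3-benzyl-5-(2-hydroxyethyl)-4-methylthiazolium chloride, iPr2NEt, THF, 50 °C) forms C2–C3 and should give the β-nitro ketone 2-[2-(allyloxy)-6-hydroxy-4-methoxyphenyl]-1-[2,4-bis(pivaloyloxy)phenyl]-3-nitropropan-1-one F2. Catalytic p-TsOH in toluene at 60 °C then closes O1–C2 by cyclodehydration to the aromatic 4-(allyloxy)-2-[2,4-bis(pivaloyloxy)phenyl]-6-methoxy-3-(nitromethyl)benzofuran F3. The nitronate and TiCl3 conditions of step 8 should convert F3 into 16.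

Step 8. Reduction may stall at a C=N stage or run on to the amine, and the enolisable β-aryloxy aldehyde may open by β-elimination of the ring A phenoxide. The fallback sets out from 13 and returns at 15. It separates reduction and hydrolysis into two mild operations. SnCl2·2H2O (divalent tin) with PhSH and Et3N in MeCN at rt should reduce the primary nitro group only as far as the aldoxime, trans-4-(allyloxy)-2-[2,4-bis(pivaloyloxy)phenyl]-6-methoxy-2,3-dihydrobenzofuran-3-carbaldehyde oxime F4. Exchange of the hydroxyimino group onto glyoxylic acid (aq. glyoxylic acid, NaOAc, THF–H2O, rt) should then release 15.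

Step 9. Hydride abstraction from C2 may be slow because ring B carries two acyloxy groups, which would leave DDQ to attack the electron-rich ring A or the allyl ether. The fallback sets out from 15 and returns at 16. It makes the C2=C3 bond by syn-elimination instead of hydride abstraction. TBSOTf and Et3N (CH2Cl2, 0 °C) should give the silyl enol ether 4-(allyloxy)-2-[2,4-bis(pivaloyloxy)phenyl]-3-[(tert-butyldimethylsilyloxy)methylene]-6-methoxy-2,3-dihydrobenzofuran F5. PhSeCl at −78 °C should selenenylate C3 on the face away from the C2 aryl group, faster than it adds to the allyl alkene, giving 4-(allyloxy)-2-[2,4-bis(pivaloyloxy)phenyl]-6-methoxy-3-(phenylselanyl)-2,3-dihydrobenzofuran-3-carbaldehyde F6. Oxidation with H2O2 and pyridine (CH2Cl2, 0 °C) should then trigger selenoxide elimination with the syn C2–H to give 16.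

Further compounds
F1 | step 7 | 2,4-bis(pivaloyloxy)benzaldehyde | CC(C)(C)C(=O)Oc1ccc(C=O)c(OC(=O)C(C)(C)C)c1
F2 | step 7 | 2-[2-(allyloxy)-6-hydroxy-4-methoxyphenyl]-1-[2,4-bis(pivaloyloxy)phenyl]-3-nitropropan-1-one (racemic) | CC(C)(C)C(=O)Oc1ccc(C(=O)C(C[N+](=O)[O-])c2c(O)cc(OC)cc2OCC=C)c(OC(=O)C(C)(C)C)c1
F3 | step 7 | 4-(allyloxy)-2-[2,4-bis(pivaloyloxy)phenyl]-6-methoxy-3-(nitromethyl)benzofuran | [O-][N+](=O)Cc1c(-c2ccc(OC(=O)C(C)(C)C)cc2OC(=O)C(C)(C)C)oc2cc(OC)cc(OCC=C)c12
F4 | step 8 | trans-4-(allyloxy)-2-[2,4-bis(pivaloyloxy)phenyl]-6-methoxy-2,3-dihydrobenzofuran-3-carbaldehyde oxime (racemic, oxime geometry mixed) | ON=C[C@H]1[C@H](c2ccc(OC(=O)C(C)(C)C)cc2OC(=O)C(C)(C)C)Oc2cc(OC)cc(OCC=C)c12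
F5 | step 9 | 4-(allyloxy)-2-[2,4-bis(pivaloyloxy)phenyl]-3-[(tert-butyldimethylsilyloxy)methylene]-6-methoxy-2,3-dihydrobenzofuran (racemic, alkene geometry mixed) | CC(C)(C)[Si](C)(C)OC=C1C(c2ccc(OC(=O)C(C)(C)C)cc2OC(=O)C(C)(C)C)Oc2cc(OC)cc(OCC=C)c12
F6 | step 9 | 4-(allyloxy)-2-[2,4-bis(pivaloyloxy)phenyl]-6-methoxy-3-(phenylselanyl)-2,3-dihydrobenzofuran-3-carbaldehyde (racemic, selenium anti to the C2 aryl group) | O=C[C@]1([Se]c2ccccc2)[C@H](c2ccc(OC(=O)C(C)(C)C)cc2OC(=O)C(C)(C)C)Oc2cc(OC)cc(OCC=C)c12
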